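The target is an oxolane (O1, C2 aryl, C3 methyl, C4 carbinol arm, C5 H2, carbinol carbon C1'). Its C3–C4 bond joins the β-carbons of two 3,4-dimethoxyphenyl-C3 units and O1 bridges benzylic C2 and C5, so it equals two cinnamyl fragments plus one H and one O. This is what allows a hydrogen-atom-transfer cyclisation–oxygenation.
Retrosynthesis: the C1'–O bond, the C3–C4 ring bond and one C–H bond of the C3 methyl are cut together, giving an (S)-1-arylallyl (E)-cinnamyl ether. The O1–C2 bond is then cut to (E)-3,4-dimethoxycinnamyl alcohol and its tert-butyl carbonate, both from veratraldehyde.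
Forward: olefination and reduction give the cinnamyl alcohol, part of it is activated as the carbonate, an iridium-catalysed branched allylic etherification joins the halves through O1–C2, and the only ring closes last at C3–C4.
Stereochemistry: C2 (S) comes from the chiral iridium catalyst. C3 (S) and C4 (R) are relayed from C2 in the 5-exo transition state (2,3-trans, 3,4-cis). C1' (R) comes from substrate-controlled oxygen capture in the same cascade.

Key step: step 5

Remark: ligand L is the (Sa,S,S) enantiomer of the binaphthol-derived N,N-bis(1-phenylethyl)phosphoramidite, assumed to give the (S)-ether as this ligand series normally does with heteroatom nucleophiles; the (Ra,R,R) ligand would be taken if the sense proved opposite.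

Step 1
Reactants: 1 veratraldehyde (3,4-dimethoxybenzaldehyde); 2 triethyl phosphonoacetate
Product: 3 ethyl (E)-3-(3,4-dimethoxyphenyl)prop-2-enoate
Conditions: NaH, THF, 0 °C to rt
Reagents that add atoms: none
Why: Horner–Wadsworth–Emmons olefination, in which the stabilised phosphonate anion adds reversibly to the aldehyde and eliminates to the favoured (E)-cinnamate.

Step 2
Reactants: 3 ethyl (E)-3-(3,4-dimethoxyphenyl)prop-2-enoate
Product: 4 (E)-3-(3,4-dimethoxyphenyl)prop-2-en-1-ol
Conditions: iBu2AlH (2.5 equiv), CH2Cl2, −78 to 0 °C; aq. KNaC4H4O6 (Rochelle salt)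
Reagents that add atoms: none
Why: 1,2-reduction of a conjugated ester by the electrophilic aluminium hydride, which should reduce the C=O twice and leave the C=C bond and the aryl ethers alone.

Step 3
Reactants: 4 (E)-3-(3,4-dimethoxyphenyl)prop-2-en-1-ol
Product: 5 tert-butyl (E)-3-(3,4-dimethoxyphenyl)prop-2-en-1-yl carbonate
Conditions: Boc2O, DMAP (cat.), CH2Cl2, 0 °C to rt
Reagents that add atoms: di-tert-butyl dicarbonate (Boc2O), CC(C)(C)OC(=O)OC(=O)OC(C)(C)C
Why: DMAP-catalysed O-acylation of the primary allylic alcohol; the tert-butyl carbonate is chosen because it resists acyl transfer to an alkoxide and ionises to CO2 and hindered tert-butoxide, which should not compete as a nucleophile in step 4.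

Step 4
Reactants: 4 (E)-3-(3,4-dimethoxyphenyl)prop-2-en-1-ol (second portion, the nucleophile); 5 tert-butyl (E)-3-(3,4-dimethoxyphenyl)prop-2-en-1-yl carbonate
Product: 8 (S)-1-(3,4-dimethoxyphenyl)prop-2-en-1-yl (E)-3-(3,4-dimethoxyphenyl)prop-2-en-1-yl ether, via lithium alkoxide 6 (not isolated), via copper alkoxide 7 (not isolated)
Conditions: 4 (2 equiv), n-BuLi, THF, 0 °C; CuI, rt; then 5 (1 equiv), [Ir(cod)Cl]2 (2 mol%), L (4 mol%), THF, rt
Reagents that add atoms: none
Why: iridium-catalysed enantioselective allylic substitution (branched-selective allylic etherification), in which the monovalent iridium–phosphoramidite catalyst ionises 5 to a π-allyl complex and the soft copper alkoxide 7 attacks its aryl-bearing terminus on the face fixed by the ligand, setting C2 as (S) and leaving both alkenes in place.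

Step 5
Reactants: 8 (S)-1-(3,4-dimethoxyphenyl)prop-2-en-1-yl (E)-3-(3,4-dimethoxyphenyl)prop-2-en-1-yl ether
Product: 10 (2S,3S,4R)-2-(3,4-dimethoxyphenyl)-4-[(R)-(3,4-dimethoxyphenyl)(hydroxy)methyl]-3-methyloxolane, via benzylic hydroperoxide 9 (not isolated)
Conditions: Mn(dpm)3 (20 mol%), PhSiH3 (2.5 equiv), iPrOH/CH2Cl2 (0.01 M), 5% O2 in N2 (1 atm), 0 °C; then PPh3, rt
Reagents that add atoms: dioxygen, O=O
Why: A manganese hydride formed from Mn(dpm)3 and PhSiH3 transfers a hydrogen atom to the terminal CH2 of the vinyl group, the secondary C3 radical adds to the cinnamyl alkene to form C3–C4, the benzylic C1' radical captures O2, and PPh3 reduces hydroperoxide 9 in the same pot before it can dehydrate to the ketone. The closest known reaction type is the Mukaiyama-type hydrogen-atom-transfer cyclisation of 1,6-dienes terminated by O2, together with 5-exo cyclisations of β-oxygenated alkyl radicals onto cinnamyl ethers. The oxolane closes in the 5-exo-trig mode through a chair-like Beckwith–Houk transition state. C3 and C4 are controlled by C2, whose aryl group sits pseudo-equatorial and so places the C4 arm trans to the aryl and cis to the C3 methyl; C1' is controlled by C4, O2 adding anti to C3 in the conformer of the benzylic radical that minimises A(1,3) strain. The step needs site selectivity in the hydrogen-atom transfer and ring closure ahead of O2 capture at C3: the first rests on the open monosubstituted vinyl group against the 1,2-disubstituted cinnamyl alkene, the second on the fast closure given by the 3-oxa tether and the aryl terminus under dilute O2 at high dilution.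

Compound list
1 | veratraldehyde (3,4-dimethoxybenzaldehyde) | COc1ccc(C=O)cc1OC | starting material
2 | triethyl phosphonoacetate | CCOC(=O)CP(=O)(OCC)OCC | starting material
3 | ethyl (E)-3-(3,4-dimethoxyphenyl)prop-2-enoate | CCOC(=O)/C=C/c1ccc(OC)c(OC)c1 | intermediate
4 | (E)-3-(3,4-dimethoxyphenyl)prop-2-en-1-ol | OC/C=C/c1ccc(OC)c(OC)c1 | intermediate
5 | tert-butyl (E)-3-(3,4-dimethoxyphenyl)prop-2-en-1-yl carbonate | CC(C)(C)OC(=O)OC/C=C/c1ccc(OC)c(OC)c1 | intermediate
6 | lithium (E)-3-(3,4-dimethoxyphenyl)prop-2-en-1-olate, the lithium alkoxide of 4 (not isolated) | [Li+].[O-]C/C=C/c1ccc(OC)c(OC)c1 | intermediate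
7 | copper (E)-3-(3,4-dimethoxyphenyl)prop-2-en-1-olate, the monovalent copper alkoxide of 4 (not isolated) | [Cu]OC/C=C/c1ccc(OC)c(OC)c1 | intermediate
8 | (S)-1-(3,4-dimethoxyphenyl)prop-2-en-1-yl (E)-3-(3,4-dimethoxyphenyl)prop-2-en-1-yl ether | COc1ccc([C@H](C=C)OC/C=C/c2ccc(OC)c(OC)c2)cc1OC | intermediate
9 | (2S,3S,4R)-2-(3,4-dimethoxyphenyl)-4-[(R)-(3,4-dimethoxyphenyl)(hydroperoxy)methyl]-3-methyloxolane (not isolated) | COc1ccc([C@H]2OC[C@H]([C@@H](OO)c3ccc(OC)c(OC)c3)[C@@H]2C)cc1OC | intermediate
10 | (2S,3S,4R)-2-(3,4-dimethoxyphenyl)-4-[(R)-(3,4-dimethoxyphenyl)(hydroxy)methyl]-3-methyloxolane, CNP0269167.1 | COc1ccc([C@H]2OC[C@H]([C@@H](O)c3ccc(OC)c(OC)c3)[C@@H]2C)cc1OC | target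

Total step count: 5
Longest linear sequence: 5 steps (1 → 3 → 4 → 5 → 8 → 10)

Steps most likely to fail

Step 5. The hydride may transfer its hydrogen atom to the conjugated cinnamyl alkene instead of the vinyl group, or O2 may intercept the C3 radical before ring closure; either diverts material to open-chain alcohols. Oxygen capture at C1' may also show little facial bias. The fallback sets out from 1 and returns at 10; it makes the C3 radical by decarboxylation and sets C1' by a reagent-controlled ketone reduction.
- An Evans syn-aldol reaction of 1 with commercial (S)-4-benzyl-3-propanoyloxazolidin-2-one (Bu2BOTf, iPr2NEt, CH2Cl2, −78 °C) should give the syn-aldol imide F1, whose (S)-carbinol carbon is the later C2.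
- Its hydroxyl is alkylated with (E)-3,4-dimethoxycinnamyl bromide F2 (from 4 and PBr3, used crude) and Ag2O in CH2Cl2, which should give the cinnamyl ether imide F3.
- LiOH/H2O2 removes the auxiliary to leave the β-alkoxy acid F4, and DCC with N-hydroxypyridine-2-thione converts it into the Barton ester F5.
- Irradiation of F5 in dilute toluene under air with tBuSH (Barton decarboxylative oxygenation) should release CO2 and the same C3 radical as in step 5, with no alkene competing for a hydride. After 5-exo closure, O2 capture and PPh3, the carbinol epimer mixture F6 is expected.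
- Dess–Martin periodinane buffered with NaHCO3 should oxidise F6 to the aryl ketone F7. It is used at once, because it is a β-alkoxy ketone with an epimerisable C4.
- Me-CBS oxazaborolidine of the appropriate hand with BH3·SMe2 should reduce F7 to 10, the aryl group acting as the large substituent.

Step 4. Branched selectivity or enantiopurity may be lost, through attack at the unsubstituted allyl terminus or through reversible ionisation of the electron-rich branched ether. The fallback sets out from 1 and returns at 8; the stereocentre comes from an enzymatic resolution and the ether bond from an SN2 alkylation.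
- CH2=CHMgBr (THF, −78 °C) adds to 1 to give racemic 1-(3,4-dimethoxyphenyl)prop-2-en-1-ol F8.
- Candida antarctica lipase B with vinyl acetate should acetylate the (R)-enantiomer to the (R)-acetate F9 and leave the (S)-alcohol F10, by the usual enantiopreference for 1-arylalkanols; the two are separated by chromatography.
- The sodium alkoxide of F10 (NaH, THF/DMF, 0 °C) is alkylated with (E)-3,4-dimethoxycinnamyl chloride F11 (from 4 and SOCl2) in the presence of Bu4NI. This Williamson etherification should give 8 without touching C2.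

Step 3. DMAP may scramble the acyl group to the symmetrical carbonate, and the electron-rich allylic carbonate may ionise during purification. The fallback sets out from 4 and returns at 8; it makes the symmetrical carbonate on purpose and lets the leaving group become the nucleophile.
- 4 (2 equiv) with 1,1'-carbonyldiimidazole and catalytic DBU in THF should give bis[(E)-3-(3,4-dimethoxyphenyl)prop-2-en-1-yl] carbonate F12.
- Under [Ir(cod)Cl]2 and L, F12 should ionise; the cinnamyl carbonate anion loses CO2 and the alkoxide so formed attacks the π-allyl complex at its aryl-bearing terminus (decarboxylative allylic etherification). This gives 8 without a mixed carbonate and without a separately prepared alkoxide.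

Further compounds
F1 | step 5 | (S)-4-benzyl-3-[(2S,3S)-3-(3,4-dimethoxyphenyl)-3-hydroxy-2-methylpropanoyl]oxazolidin-2-one | COc1ccc([C@@H](O)[C@H](C)C(=O)N2C(=O)OC[C@@H]2Cc2ccccc2)cc1OC
F2 | step 5 | (E)-4-(3-bromoprop-1-en-1-yl)-1,2-dimethoxybenzene | BrC/C=C/c1ccc(OC)c(OC)c1
F3 | step 5 | (S)-4-benzyl-3-[(2S,3S)-3-(3,4-dimethoxyphenyl)-3-{[(E)-3-(3,4-dimethoxyphenyl)prop-2-en-1-yl]oxy}-2-methylpropanoyl]oxazolidin-2-one | COc1ccc([C@@H](OC/C=C/c2ccc(OC)c(OC)c2)[C@H](C)C(=O)N2C(=O)OC[C@@H]2Cc2ccccc2)cc1OC
F4 | step 5 | (2S,3S)-3-(3,4-dimethoxyphenyl)-3-{[(E)-3-(3,4-dimethoxyphenyl)prop-2-en-1-yl]oxy}-2-methylpropanoic acid | COc1ccc([C@@H](OC/C=C/c2ccc(OC)c(OC)c2)[C@H](C)C(=O)O)cc1OC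
F5 | step 5 | 2-thioxopyridin-1(2H)-yl (2S,3S)-3-(3,4-dimethoxyphenyl)-3-{[(E)-3-(3,4-dimethoxyphenyl)prop-2-en-1-yl]oxy}-2-methylpropanoate | COc1ccc([C@@H](OC/C=C/c2ccc(OC)c(OC)c2)[C@H](C)C(=O)ON2C=CC=CC2=S)cc1OC
F6 | step 5 | (3,4-dimethoxyphenyl)[(3R,4S,5S)-5-(3,4-dimethoxyphenyl)-4-methyloxolan-3-yl]methanol, mixture of epimers at the carbinol carbon | COc1ccc([C@H]2OC[C@H](C(O)c3ccc(OC)c(OC)c3)[C@@H]2C)cc1OC
F7 | step 5 | (3,4-dimethoxyphenyl)[(3R,4S,5S)-5-(3,4-dimethoxyphenyl)-4-methyloxolan-3-yl]methanone | COc1ccc([C@H]2OC[C@H](C(=O)c3ccc(OC)c(OC)c3)[C@@H]2C)cc1OC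
F8 | step 4 | racemic 1-(3,4-dimethoxyphenyl)prop-2-en-1-ol | COc1ccc(C(O)C=C)cc1OC
F9 | step 4 | (R)-1-(3,4-dimethoxyphenyl)prop-2-en-1-yl acetate | COc1ccc([C@@H](C=C)OC(C)=O)cc1OC
F10 | step 4 | (S)-1-(3,4-dimethoxyphenyl)prop-2-en-1-ol | COc1ccc([C@H](C=C)O)cc1OC
F11 | step 4 | (E)-4-(3-chloroprop-1-en-1-yl)-1,2-dimethoxybenzene | ClC/C=C/c1ccc(OC)c(OC)c1
F12 | step 3 | bis[(E)-3-(3,4-dimethoxyphenyl)prop-2-en-1-yl] carbonate | O=C(OC/C=C/c1ccc(OC)c(OC)c1)OC/C=C/c1ccc(OC)c(OC)c1
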